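**Strategy.** Everything rests on cutting both benzene rings that flank C4-U back to furans. Ring A (C4a-U to C8a-U) and ring D (C4a-L to C8a-L) are each a 2,3,4-trioxygenated phenyl group on C4-U: the ortho oxygens O1-U and O7-L map onto furan ring oxygens, and their two neighbours onto the ether groups of a 3,4-dialkoxyfuran. Two molecules of 3,4-bis(benzyloxy)furan and penta-1,4-diyn-3-one, handled only as a cold fresh solution, should therefore give both rings in one flask by twofold Diels–Alder addition and chelation-directed opening of the oxygen bridges. The symmetric bis(ortho-hydroxyaryl) ketone that results is desymmetrised by lactonisation, and all five stereocentres are then set by catalyst- or substrate-controlled steps.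

Key step: step 7

Remark on labels: from 18 to 37 the carbon that becomes C4-U is labelled R although its geometry is that of the (4S) centre of the target; only the CIP ranking of ring D against ring A changes when O7-L loses its benzyl group in step 23.
Remark on catalysts: the hand of DTBM-SEGPHOS (step 11) and of t-BuPyOx (step 17) is assumed to be the one that gives the configuration drawn; the antipodal ligand is used if a test shows otherwise.
Remark on the lower unit: heterogeneous reduction of a flavonol would fix C2-L, C3-L and C4-L only relative to one another, so C2-L is set by a catalyst and C4-L and C3-L follow from it.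
Abbreviation: Chr = (2S,4R)-7,8-bis(benzyloxy)-2-[4-(benzyloxy)phenyl]chroman-4-yl.

**Route**

Step 1
Reactants: 1 dimethyl diglycolate; 2 dimethyl oxalate
Product: 3 dimethyl 3,4-dihydroxyfuran-2,5-dicarboxylate
Conditions: NaOMe, MeOH, reflux; then aq. HCl
Reagents that add atoms: none
Why: Twofold Claisen condensation of the two diglycolate methylene groups on the oxalate (Hinsberg furan synthesis) should close the ring, and the enolised diketone is the aromatic 3,4-dihydroxyfuran.

Step 2
Reactants: 3 dimethyl 3,4-dihydroxyfuran-2,5-dicarboxylate; 4 benzyl bromide (2.2 equivalents)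
Product: 5 dimethyl 3,4-bis(benzyloxy)furan-2,5-dicarboxylate
Conditions: BnBr (2.2 equiv), K2CO3 (3 equiv), DMF, 60 °C
Reagents that add atoms: none
Why: Twofold Williamson etherification, one molecule of benzyl bromide for each of the two acidic enolic hydroxyl groups, should be clean because the esters leave no other nucleophilic site.

Step 3
Reactants: 5 dimethyl 3,4-bis(benzyloxy)furan-2,5-dicarboxylate
Product: 6 3,4-bis(benzyloxy)furan-2,5-dicarboxylic acid
Conditions: NaOH, H2O/EtOH, reflux; then aq. HCl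
Reagents that add atoms: sodium hydroxide, [Na+].[OH-]
Why: Ester saponification, to which the benzyl ethers and the furan are inert.

Step 4
Reactants: 6 3,4-bis(benzyloxy)furan-2,5-dicarboxylic acid
Product: 7 3,4-bis(benzyloxy)furan
Conditions: Cu powder, quinoline, 190 °C, N2; kept cold under argon and used soon
Reagents that add atoms: none
Why: Copper-mediated protodecarboxylation of furan-2-carboxylic acids is the classical end of the Hinsberg route and should free both alpha positions of the diene.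

Step 5
Reactants: 8 ethyl formate; 9 ethynylmagnesium bromide (2.2 equivalents)
Product: 10 penta-1,4-diyn-3-ol
Conditions: HC≡CMgBr (2.2 equiv), THF, 0 °C to rt; then dilute aq. HCl
Reagents that add atoms: none
Why: Twofold Grignard addition to a formate ester gives the symmetric secondary carbinol, the intermediate ynal being more electrophilic than the ester.

Step 6
Reactants: 10 penta-1,4-diyn-3-ol
Product: 11 penta-1,4-diyn-3-one
Conditions: activated MnO2, CH2Cl2, 0 °C; filtered through Celite, filtrate kept cold, never concentrated, used at once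
Reagents that add atoms: none
Why: MnO2 oxidises the doubly propargylic alcohol under neutral conditions, and filtration delivers the sensitive diynone as a reagent-free solution.

Step 7
Reactants: 7 3,4-bis(benzyloxy)furan (2.1 equivalents); 11 penta-1,4-diyn-3-one
Product: 14 bis[3,4-bis(benzyloxy)-2-hydroxyphenyl]methanone, via mono-adduct 12 (not isolated), via bis-adduct 13 (not isolated)
Conditions: CH2Cl2, 0 °C to rt, dark; then MgBr2·OEt2 (2.5 equiv), −40 to 0 °C; aq. NH4Cl
Reagents that add atoms: none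
Why: Each ynone arm is an electron-poor two-carbon partner for the electron-rich dialkoxyfuran, so two thermal concerted [4+2] cycloadditions should give the bis(7-oxanorbornadiene) 13, and because the furan is symmetric there is no orientation to control; the closest known chemistry is the Diels–Alder addition of furans to acetylenic ketones followed by acid isomerisation of the 7-oxanorbornadienes to phenols. MgBr2 should then bind the ketone oxygen and the neighbouring bridge oxygens as a chelate, the bridge C–O bond remote from the carbonyl should ionise to an allyl cation capped by a benzyloxy group as an oxocarbenium ion, and loss of the proton from the oxygen-bearing bridgehead carbon aromatises the ring. Ring A thus closes by intermolecular cycloaddition forming C4a–C8a and C5–C6, ring D by the same mode forming C6–C7 and C4a–C5, each six-membered ring then becoming benzenoid, with the bridge oxygens ending as O1-U and O7-L. No stereocentre is created, since the bridgehead centres of 12 and 13 vanish on aromatisation. The selectivity required is regiochemical, oxygen kept ortho and not meta to the carbonyl; it is secured by the six-membered magnesium chelate, which survives only if the near C–O bond is retained, and by the chelated ortho-acyl phenoxide that this pathway delivers. The intrinsic electronic preference of an acyl-substituted bridge may point the other way, which is why a chelating Lewis acid is used in place of a protic acid; the 2.1:1 stoichiometry, low temperature and prompt opening should keep the strained enone bonds of 13 from taking up a third furan.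

Step 8
Reactants: 14 bis[3,4-bis(benzyloxy)-2-hydroxyphenyl]methanone
Product: 15 7,8-bis(benzyloxy)-4-[3,4-bis(benzyloxy)-2-hydroxyphenyl]-2H-chromen-2-one
Conditions: Ph3P=CHCO2Et (1.2 equiv), toluene, reflux
Reagents that add atoms: ethyl (triphenylphosphoranylidene)acetate, CCOC(=O)C=P(c1ccccc1)(c1ccccc1)c1ccccc1
Why: A phenol should transesterify the stabilised ylide and the aryl ester ylide should then olefinate the ortho ketone intramolecularly (Wittig lactonisation); either phenol gives the same coumarin, and the phenol left over now marks ring D.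

Step 9
Reactants: 15 7,8-bis(benzyloxy)-4-[3,4-bis(benzyloxy)-2-hydroxyphenyl]-2H-chromen-2-one
Product: 16 7,8-bis(benzyloxy)-4-[3,4-bis(benzyloxy)-5-bromo-2-hydroxyphenyl]-2H-chromen-2-one
Conditions: NBS (1.0 equiv), MeCN, −20 °C
Reagents that add atoms: N-bromosuccinimide, O=C1CCC(=O)N1Br
Why: Electrophilic aromatic bromination should go para to the only free phenol (the future C4a-L), because both ortho positions are blocked and the coumarin ring is deactivated by its lactone.

Step 10
Reactants: 16 7,8-bis(benzyloxy)-4-[3,4-bis(benzyloxy)-5-bromo-2-hydroxyphenyl]-2H-chromen-2-one; 4 benzyl bromide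
Product: 17 7,8-bis(benzyloxy)-4-[2,3,4-tris(benzyloxy)-5-bromophenyl]-2H-chromen-2-one
Conditions: K2CO3, DMF, 40 °C
Reagents that add atoms: none
Why: Williamson etherification caps O7-L so that every phenol is a benzyl ether before the hydride and organometallic steps.

Step 11
Reactants: 17 7,8-bis(benzyloxy)-4-[2,3,4-tris(benzyloxy)-5-bromophenyl]-2H-chromen-2-one
Product: 18 (4R)-7,8-bis(benzyloxy)-4-[2,3,4-tris(benzyloxy)-5-bromophenyl]chroman-2-one
Conditions: Cu(OAc)2·H2O (cat.), (S)-DTBM-SEGPHOS (cat.), (EtO)2MeSiH, t-BuOH, toluene, 0 °C to rt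
Reagents that add atoms: none
Why: Copper hydride formed in situ and bound to the bulky bisphosphine should deliver hydride to C4 on one face of the flat lactone, with tert-butanol protonating the copper enolate (copper hydride-catalysed asymmetric conjugate reduction of 4-arylcoumarins), so the ligand alone sets C4-U.

Step 12
Reactants: 18 (4R)-7,8-bis(benzyloxy)-4-[2,3,4-tris(benzyloxy)-5-bromophenyl]chroman-2-one
Product: 20 (4R)-7,8-bis(benzyloxy)-4-[2,3,4-tris(benzyloxy)-5-bromophenyl]chroman-2-yl acetate (both C2 epimers), via aluminium-bound lactol 19 (not isolated)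
Conditions: i-Bu2AlH, CH2Cl2, −78 °C; then pyridine, DMAP, Ac2O, −78 to 0 °C
Reagents that add atoms: acetic anhydride, CC(=O)OC(C)=O
Why: The hydride stops at the tetrahedral aluminium hemiacetal at −78 °C and this is acetylated in the same flask (reductive acetylation of a lactone); the mixed C2 configuration is of no consequence because both epimers ionise to one cation.

Step 13
Reactants: 20 (4R)-7,8-bis(benzyloxy)-4-[2,3,4-tris(benzyloxy)-5-bromophenyl]chroman-2-yl acetate; 21 1-(benzyloxy)-4-bromobenzene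
Product: 24 (2S,4R)-7,8-bis(benzyloxy)-2-[4-(benzyloxy)phenyl]-4-[2,3,4-tris(benzyloxy)-5-bromophenyl]chromane, via arylmagnesium bromide 22 (not isolated), via arylzinc bromide 23 (not isolated)
Conditions: 21, Mg, THF; ZnBr2, 0 °C; solvent changed to toluene; then 20, TMSOTf, CH2Cl2, −78 to −40 °C
Reagents that add atoms: none
Why: TMSOTf should ionise the acetate to the chroman-2-yl oxocarbenium ion and the arylzinc should add along the axial trajectory of its half-chair on the face away from the pseudoequatorial C4 aryl group (organozinc addition to an alpha-acetoxy ether), which gives the 2,4-trans flavan and sets C2-U.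

Step 14
Reactants: 24 (2S,4R)-7,8-bis(benzyloxy)-2-[4-(benzyloxy)phenyl]-4-[2,3,4-tris(benzyloxy)-5-bromophenyl]chromane
Product: 26 1-[2,3,4-tris(benzyloxy)-5-Chr-phenyl]ethan-1-one, via enol ether 25 (not isolated)
Conditions: tributyl(1-ethoxyvinyl)stannane, PdCl2(PPh3)2 (cat.), toluene, 100 °C; then 1 M HCl, THF, rt
Reagents that add atoms: tributyl(1-ethoxyvinyl)stannane, CCOC(=C)[Sn](CCCC)(CCCC)CCCC; water, O
Why: Stille coupling of the single aryl bromide with an acetyl anion equivalent and mild hydrolysis of the enol ether should place the acetyl group on C4a-L without touching either stereocentre.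

Step 15
Reactants: 26 1-[2,3,4-tris(benzyloxy)-5-Chr-phenyl]ethan-1-one
Product: 27 1-[3,4-bis(benzyloxy)-2-hydroxy-5-Chr-phenyl]ethan-1-one
Conditions: MgBr2·OEt2 (3 equiv), toluene/Et2O, 60 °C; dilute aq. HCl
Reagents that add atoms: none
Why: Magnesium chelated between the ketone oxygen and the one ortho ether oxygen activates only that benzyl ether for cleavage by bromide (selective debenzylation ortho to a carbonyl), which frees O1-L alone.

Step 16
Reactants: 27 1-[3,4-bis(benzyloxy)-2-hydroxy-5-Chr-phenyl]ethan-1-one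
Product: 29 7,8-bis(benzyloxy)-6-Chr-4H-chromen-4-one, via enaminone 28 (not isolated)
Conditions: Me2NCH(OMe)2, toluene, 90 °C; then Amberlyst 15, CH2Cl2, rt
Reagents that add atoms: N,N-dimethylformamide dimethyl acetal, COC(OC)N(C)C
Why: Condensation at the acetyl methyl group gives the enaminone, and acid-induced addition of the phenol with loss of dimethylamine closes the pyranone (standard chromone synthesis).

Step 17
Reactants: 29 7,8-bis(benzyloxy)-6-Chr-4H-chromen-4-one; 30 [4-(benzyloxy)phenyl]boronic acid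
Product: 31 (2S)-7,8-bis(benzyloxy)-2-[4-(benzyloxy)phenyl]-6-Chr-chroman-4-one
Conditions: Pd(OCOCF3)2 (cat.), (R)-t-BuPyOx (cat.), NH4PF6, H2O, ClCH2CH2Cl, 60 °C
Reagents that add atoms: none
Why: The cationic aryl complex of divalent palladium carrying the pyridine–oxazoline ligand should add across C2=C3 and protonolysis of the palladium enolate should release the flavanone (palladium-catalysed asymmetric conjugate addition of arylboronic acids to chromones), so C2-L is set by the catalyst and not by the distant upper unit.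

Step 18
Reactants: 31 (2S)-7,8-bis(benzyloxy)-2-[4-(benzyloxy)phenyl]-6-Chr-chroman-4-one
Product: 32 (2S,4S)-7,8-bis(benzyloxy)-2-[4-(benzyloxy)phenyl]-6-Chr-chroman-4-ol
Conditions: NaBH4, THF/MeOH, 0 °C; water
Reagents that add atoms: none
Why: Axial hydride attack on the flavanone with its equatorial C2 aryl group gives the equatorial 2,4-cis alcohol, the usual outcome of borohydride reduction of flavanones.

Step 19
Reactants: 32 (2S,4S)-7,8-bis(benzyloxy)-2-[4-(benzyloxy)phenyl]-6-Chr-chroman-4-ol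
Product: 33 (2S)-7,8-bis(benzyloxy)-2-[4-(benzyloxy)phenyl]-6-Chr-2H-chromene
Conditions: Burgess reagent, toluene, 50 °C, dark
Reagents that add atoms: none
Why: Neutral dehydration of the activated benzylic alcohol can only give the C3=C4 alkene because C4a carries no hydrogen, and C2-L is untouched.

Step 20
Reactants: 33 (2S)-7,8-bis(benzyloxy)-2-[4-(benzyloxy)phenyl]-6-Chr-2H-chromene
Product: 35 (2R,3S,4R)-4,7,8-tris(benzyloxy)-2-[4-(benzyloxy)phenyl]-6-Chr-chroman-3-ol, via epoxide 34 (not isolated)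
Conditions: dimethyldioxirane in acetone, CH2Cl2, −40 °C; then BnOH (excess), PPTS (cat.), −40 to 0 °C
Reagents that add atoms: dimethyldioxirane, CC1(C)OO1; benzyl alcohol, OCc1ccccc1
Why: The dioxirane should epoxidise the electron-rich styrene-type alkene on the face away from the C2 aryl group, and benzyl alcohol should open the labile epoxide at benzylic C4 (activated by para O7-L and ortho O1-L) anti to the C3 oxygen, which gives the 2,3-trans-3,4-trans product and places the C4-L oxygen cis to the aryl group.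

Step 21
Reactants: 35 (2R,3S,4R)-4,7,8-tris(benzyloxy)-2-[4-(benzyloxy)phenyl]-6-Chr-chroman-3-ol
Product: 36 (2R,4R)-4,7,8-tris(benzyloxy)-2-[4-(benzyloxy)phenyl]-6-Chr-chroman-3-one
Conditions: Dess–Martin periodinane, NaHCO3, CH2Cl2, 0 °C to rt
Reagents that add atoms: none
Why: Buffered Dess–Martin oxidation of the secondary alcohol removes the wrongly configured C3 centre without enolising the two flanking centres, as in the oxidation of 2,3-trans flavan-3-ols to flavan-3-ones.

Step 22
Reactants: 36 (2R,4R)-4,7,8-tris(benzyloxy)-2-[4-(benzyloxy)phenyl]-6-Chr-chroman-3-one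
Product: 37 (2R,3R,4R)-4,7,8-tris(benzyloxy)-2-[4-(benzyloxy)phenyl]-6-Chr-chroman-3-ol
Conditions: LiBH(s-Bu)3 (L-Selectride), LiBr, THF, −78 °C; water
Reagents that add atoms: none
Why: The bulky hydride should attack the ketone from the face opposite to the C2 aryl and C4 benzyloxy groups, which are cis to each other, so the new hydroxyl group ends cis to both (the flavan-3-one to 2,3-cis-flavan-3-ol reduction), completing the all-cis lower unit and setting C3-L.

Step 23
Reactants: 37 (2R,3R,4R)-4,7,8-tris(benzyloxy)-2-[4-(benzyloxy)phenyl]-6-Chr-chroman-3-ol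
Product: 38 (2R,3R,4R)-6-[(2S,4S)-7,8-dihydroxy-2-(4-hydroxyphenyl)chroman-4-yl]-2-(4-hydroxyphenyl)chromane-3,4,7,8-tetrol (CNP0209379.1)
Conditions: H2 (1 atm), Pd(OH)2/C, THF/MeOH, rt, neutral, stopped at full debenzylation
Reagents that add atoms: none
Why: Hydrogenolysis should cleave the seven primary benzyl C–O bonds faster than the secondary, electron-rich benzylic C–O bonds at C2-U, C2-L and C4-L under neutral conditions, as in the debenzylation of protected flavan-3-ols, and no stereocentre is involved.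

**Compound list**

1 | dimethyl diglycolate | COC(=O)COCC(=O)OC | starting material
2 | dimethyl oxalate | COC(=O)C(=O)OC | starting material
3 | dimethyl 3,4-dihydroxyfuran-2,5-dicarboxylate | COC(=O)c1oc(C(=O)OC)c(O)c1O | intermediate
4 | benzyl bromide | BrCc1ccccc1 | starting material
5 | dimethyl 3,4-bis(benzyloxy)furan-2,5-dicarboxylate | COC(=O)c1oc(C(=O)OC)c(OCc2ccccc2)c1OCc1ccccc1 | intermediate
6 | 3,4-bis(benzyloxy)furan-2,5-dicarboxylic acid | OC(=O)c1oc(C(=O)O)c(OCc2ccccc2)c1OCc1ccccc1 | intermediate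
7 | 3,4-bis(benzyloxy)furan | c1occ(OCc2ccccc2)c1OCc1ccccc1 | intermediate
8 | ethyl formate | CCOC=O | starting material
9 | ethynylmagnesium bromide | C#C[Mg]Br | starting material
10 | penta-1,4-diyn-3-ol | C#CC(O)C#C | intermediate
11 | penta-1,4-diyn-3-one | C#CC(=O)C#C | intermediate
12 | 1-[5,6-bis(benzyloxy)-7-oxabicyclo[2.2.1]hepta-2,5-dien-2-yl]prop-2-yn-1-one (racemic mono-adduct) | C#CC(=O)C1=CC2OC1C(OCc1ccccc1)=C2OCc1ccccc1 | intermediate
13 | bis[5,6-bis(benzyloxy)-7-oxabicyclo[2.2.1]hepta-2,5-dien-2-yl]methanone (mixture of diastereomers) | O=C(C1=CC2OC1C(OCc1ccccc1)=C2OCc1ccccc1)C1=CC2OC1C(OCc1ccccc1)=C2OCc1ccccc1 | intermediate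
14 | bis[3,4-bis(benzyloxy)-2-hydroxyphenyl]methanone | O=C(c1ccc(OCc2ccccc2)c(OCc2ccccc2)c1O)c1ccc(OCc2ccccc2)c(OCc2ccccc2)c1O | intermediate
15 | 7,8-bis(benzyloxy)-4-[3,4-bis(benzyloxy)-2-hydroxyphenyl]-2H-chromen-2-one | O=C1C=C(c2ccc(OCc3ccccc3)c(OCc3ccccc3)c2O)c2ccc(OCc3ccccc3)c(OCc3ccccc3)c2O1 | intermediate
16 | 7,8-bis(benzyloxy)-4-[3,4-bis(benzyloxy)-5-bromo-2-hydroxyphenyl]-2H-chromen-2-one | O=C1C=C(c2cc(Br)c(OCc3ccccc3)c(OCc3ccccc3)c2O)c2ccc(OCc3ccccc3)c(OCc3ccccc3)c2O1 | intermediate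
17 | 7,8-bis(benzyloxy)-4-[2,3,4-tris(benzyloxy)-5-bromophenyl]-2H-chromen-2-one | O=C1C=C(c2cc(Br)c(OCc3ccccc3)c(OCc3ccccc3)c2OCc2ccccc2)c2ccc(OCc3ccccc3)c(OCc3ccccc3)c2O1 | intermediate
18 | (4R)-7,8-bis(benzyloxy)-4-[2,3,4-tris(benzyloxy)-5-bromophenyl]chroman-2-one | O=C1C[C@@H](c2cc(Br)c(OCc3ccccc3)c(OCc3ccccc3)c2OCc2ccccc2)c2ccc(OCc3ccccc3)c(OCc3ccccc3)c2O1 | intermediate
19 | (4R)-7,8-bis(benzyloxy)-4-[2,3,4-tris(benzyloxy)-5-bromophenyl]chroman-2-ol (C2 epimers, present as its diisobutylaluminium alkoxide) | OC1C[C@@H](c2cc(Br)c(OCc3ccccc3)c(OCc3ccccc3)c2OCc2ccccc2)c2ccc(OCc3ccccc3)c(OCc3ccccc3)c2O1 | intermediate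
20 | (4R)-7,8-bis(benzyloxy)-4-[2,3,4-tris(benzyloxy)-5-bromophenyl]chroman-2-yl acetate (C2 epimers) | CC(=O)OC1C[C@@H](c2cc(Br)c(OCc3ccccc3)c(OCc3ccccc3)c2OCc2ccccc2)c2ccc(OCc3ccccc3)c(OCc3ccccc3)c2O1 | intermediate
21 | 1-(benzyloxy)-4-bromobenzene | Brc1ccc(OCc2ccccc2)cc1 | starting material
22 | [4-(benzyloxy)phenyl]magnesium bromide | Br[Mg]c1ccc(OCc2ccccc2)cc1 | intermediate
23 | [4-(benzyloxy)phenyl]zinc bromide | Br[Zn]c1ccc(OCc2ccccc2)cc1 | intermediate
24 | (2S,4R)-7,8-bis(benzyloxy)-2-[4-(benzyloxy)phenyl]-4-[2,3,4-tris(benzyloxy)-5-bromophenyl]chromane (2,4-trans) | C(c6ccccc6)Oc1ccc([C@@H]2C[C@@H](c3cc(Br)c(OCc6ccccc6)c(OCc6ccccc6)c3OCc6ccccc6)c3ccc(OCc6ccccc6)c(OCc6ccccc6)c3O2)cc1 | intermediate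
25 | (2S,4R)-7,8-bis(benzyloxy)-2-[4-(benzyloxy)phenyl]-4-[2,3,4-tris(benzyloxy)-5-(1-ethoxyvinyl)phenyl]chromane | C(c6ccccc6)Oc1ccc([C@@H]2C[C@@H](c3cc(C(=C)OCC)c(OCc6ccccc6)c(OCc6ccccc6)c3OCc6ccccc6)c3ccc(OCc6ccccc6)c(OCc6ccccc6)c3O2)cc1 | intermediate
26 | 1-[2,3,4-tris(benzyloxy)-5-Chr-phenyl]ethan-1-one | C(c6ccccc6)Oc1ccc([C@@H]2C[C@@H](c3cc(C(C)=O)c(OCc6ccccc6)c(OCc6ccccc6)c3OCc6ccccc6)c3ccc(OCc6ccccc6)c(OCc6ccccc6)c3O2)cc1 | intermediate
27 | 1-[3,4-bis(benzyloxy)-2-hydroxy-5-Chr-phenyl]ethan-1-one | C(c6ccccc6)Oc1ccc([C@@H]2C[C@@H](c3cc(C(C)=O)c(O)c(OCc6ccccc6)c3OCc6ccccc6)c3ccc(OCc6ccccc6)c(OCc6ccccc6)c3O2)cc1 | intermediate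
28 | (2E)-1-[3,4-bis(benzyloxy)-2-hydroxy-5-Chr-phenyl]-3-(dimethylamino)prop-2-en-1-one | C(c6ccccc6)Oc1ccc([C@@H]2C[C@@H](c3cc(C(=O)/C=C/N(C)C)c(O)c(OCc6ccccc6)c3OCc6ccccc6)c3ccc(OCc6ccccc6)c(OCc6ccccc6)c3O2)cc1 | intermediate
29 | 7,8-bis(benzyloxy)-6-Chr-4H-chromen-4-one | C(c6ccccc6)Oc1ccc([C@@H]2C[C@@H](c3cc4c(c(OCc6ccccc6)c3OCc6ccccc6)OC=CC4=O)c3ccc(OCc6ccccc6)c(OCc6ccccc6)c3O2)cc1 | intermediate
30 | [4-(benzyloxy)phenyl]boronic acid | OB(O)c1ccc(OCc2ccccc2)cc1 | starting material
31 | (2S)-7,8-bis(benzyloxy)-2-[4-(benzyloxy)phenyl]-6-Chr-chroman-4-one | C(c6ccccc6)Oc1ccc([C@@H]2C[C@@H](c3cc4c(c(OCc6ccccc6)c3OCc6ccccc6)O[C@H](c3ccc(OCc6ccccc6)cc3)CC4=O)c3ccc(OCc6ccccc6)c(OCc6ccccc6)c3O2)cc1 | intermediate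
32 | (2S,4S)-7,8-bis(benzyloxy)-2-[4-(benzyloxy)phenyl]-6-Chr-chroman-4-ol (2,4-cis) | C(c6ccccc6)Oc1ccc([C@@H]2C[C@@H](c3cc4c(c(OCc6ccccc6)c3OCc6ccccc6)O[C@H](c3ccc(OCc6ccccc6)cc3)C[C@@H]4O)c3ccc(OCc6ccccc6)c(OCc6ccccc6)c3O2)cc1 | intermediate
33 | (2S)-7,8-bis(benzyloxy)-2-[4-(benzyloxy)phenyl]-6-Chr-2H-chromene | C(c6ccccc6)Oc1ccc([C@@H]2C[C@@H](c3cc4c(c(OCc6ccccc6)c3OCc6ccccc6)O[C@H](c3ccc(OCc6ccccc6)cc3)C=C4)c3ccc(OCc6ccccc6)c(OCc6ccccc6)c3O2)cc1 | intermediate
34 | (2R,3S,4S)-7,8-bis(benzyloxy)-2-[4-(benzyloxy)phenyl]-6-Chr-3,4-epoxychromane (epoxide trans to the C2 aryl group) | C(c6ccccc6)Oc1ccc([C@@H]2C[C@@H](c3cc4c(c(OCc6ccccc6)c3OCc6ccccc6)O[C@H](c3ccc(OCc6ccccc6)cc3)[C@H]5O[C@@H]45)c3ccc(OCc6ccccc6)c(OCc6ccccc6)c3O2)cc1 | intermediate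
35 | (2R,3S,4R)-4,7,8-tris(benzyloxy)-2-[4-(benzyloxy)phenyl]-6-Chr-chroman-3-ol (2,3-trans-3,4-trans) | C(c6ccccc6)Oc1ccc([C@@H]2C[C@@H](c3cc4c(c(OCc6ccccc6)c3OCc6ccccc6)O[C@H](c3ccc(OCc6ccccc6)cc3)[C@@H](O)[C@@H]4OCc6ccccc6)c3ccc(OCc6ccccc6)c(OCc6ccccc6)c3O2)cc1 | intermediate
36 | (2R,4R)-4,7,8-tris(benzyloxy)-2-[4-(benzyloxy)phenyl]-6-Chr-chroman-3-one (2,4-cis) | C(c6ccccc6)Oc1ccc([C@@H]2C[C@@H](c3cc4c(c(OCc6ccccc6)c3OCc6ccccc6)O[C@H](c3ccc(OCc6ccccc6)cc3)C(=O)[C@@H]4OCc6ccccc6)c3ccc(OCc6ccccc6)c(OCc6ccccc6)c3O2)cc1 | intermediate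
37 | (2R,3R,4R)-4,7,8-tris(benzyloxy)-2-[4-(benzyloxy)phenyl]-6-Chr-chroman-3-ol (all-cis) | C(c6ccccc6)Oc1ccc([C@@H]2C[C@@H](c3cc4c(c(OCc6ccccc6)c3OCc6ccccc6)O[C@H](c3ccc(OCc6ccccc6)cc3)[C@H](O)[C@@H]4OCc6ccccc6)c3ccc(OCc6ccccc6)c(OCc6ccccc6)c3O2)cc1 | intermediate
38 | (2R,3R,4R)-6-[(2S,4S)-7,8-dihydroxy-2-(4-hydroxyphenyl)chroman-4-yl]-2-(4-hydroxyphenyl)chromane-3,4,7,8-tetrol | Oc1ccc([C@@H]2C[C@@H](c3cc4c(c(O)c3O)O[C@H](c3ccc(O)cc3)[C@H](O)[C@@H]4O)c3ccc(O)c(O)c3O2)cc1 | target

**Count and risks**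

Total: 23 steps. Longest linear sequence: 21 steps (steps 1–4 and 7–23, from dimethyl diglycolate 1); the diynone branch (steps 5 and 6) has two steps.

Steps most likely to fail:

1. Step 7. What may go wrong: ionisation of the bridge C–O bond next to the acyl-bearing carbon, so that oxygen ends meta to the ketone; conjugate addition of the furan to the ynone in place of cycloaddition; uptake of a third furan by 13; polymerisation of 11. Fallback (Friedel–Crafts construction of the ketone in place of ring synthesis): it sets out from benzyl bromide 4, the one route compound it needs, and comes back at 14. Commercial pyrogallol is acylated at C4 by commercial 2,3,4-trihydroxybenzoic acid (BF3·OEt2, 90 °C) to give bis(2,3,4-trihydroxyphenyl)methanone F1. F1 is then benzylated with four equivalents of 4 (K2CO3, DMF, rt), the two hydroxyl groups hydrogen-bonded to the ketone reacting last, which gives 14.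

2. Step 13. What may go wrong: loss of facial control at the oxocarbenium ion (2,4-cis product); capture of the cation by the electron-rich C4 aryl ring; slow aryl transfer from zinc. Fallback (no cation; C2-U set by a reagent and closed by substitution): it sets out from 18 and comes back at 24. Aminolysis of 18 (MeNH(OMe)·HCl, i-PrMgCl, THF) gives (3R)-3-[3,4-bis(benzyloxy)-2-hydroxyphenyl]-N-methoxy-N-methyl-3-[2,3,4-tris(benzyloxy)-5-bromophenyl]propanamide F2. Excess 22 converts F2 into (3R)-1-[4-(benzyloxy)phenyl]-3-[3,4-bis(benzyloxy)-2-hydroxyphenyl]-3-[2,3,4-tris(benzyloxy)-5-bromophenyl]propan-1-one F3. Noyori transfer hydrogenation (RuCl[(R,R)-TsDPEN](p-cymene), HCO2H/Et3N) gives (1R,3R)-1-[4-(benzyloxy)phenyl]-3-[3,4-bis(benzyloxy)-2-hydroxyphenyl]-3-[2,3,4-tris(benzyloxy)-5-bromophenyl]propan-1-ol F4. Mitsunobu etherification (PPh3, DIAD, THF) closes the pyran ring with inversion to give 24.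

3. Step 11. What may go wrong: slow or poorly face-selective hydride delivery to the congested, doubly aryl-substituted C4; over-reduction of the lactone. Fallback (homogeneous asymmetric hydrogenation of the ring-opened acrylate): it sets out from 17 and comes back at 18. NaOH in aqueous MeOH opens the lactone to disodium (2E)-3-[3,4-bis(benzyloxy)-2-oxidophenyl]-3-[2,3,4-tris(benzyloxy)-5-bromophenyl]prop-2-enoate F5. Hydrogenation ([Rh(cod)Cl]2, Chiraphos, H2, MeOH) followed by aq. HCl gives (3R)-3-[3,4-bis(benzyloxy)-2-hydroxyphenyl]-3-[2,3,4-tris(benzyloxy)-5-bromophenyl]propanoic acid F6. Warming F6 with TsOH in toluene closes the lactone to 18.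

**Further compounds**

F1 | step 7 | bis(2,3,4-trihydroxyphenyl)methanone | O=C(c1ccc(O)c(O)c1O)c1ccc(O)c(O)c1O
F2 | step 13 | (3R)-3-[3,4-bis(benzyloxy)-2-hydroxyphenyl]-N-methoxy-N-methyl-3-[2,3,4-tris(benzyloxy)-5-bromophenyl]propanamide | CON(C)C(=O)C[C@@H](c1cc(Br)c(OCc2ccccc2)c(OCc2ccccc2)c1OCc1ccccc1)c1ccc(OCc2ccccc2)c(OCc2ccccc2)c1O
F3 | step 13 | (3R)-1-[4-(benzyloxy)phenyl]-3-[3,4-bis(benzyloxy)-2-hydroxyphenyl]-3-[2,3,4-tris(benzyloxy)-5-bromophenyl]propan-1-one | O=C(c1ccc(OCc2ccccc2)cc1)C[C@@H](c1cc(Br)c(OCc2ccccc2)c(OCc2ccccc2)c1OCc1ccccc1)c1ccc(OCc2ccccc2)c(OCc2ccccc2)c1O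
F4 | step 13 | (1R,3R)-1-[4-(benzyloxy)phenyl]-3-[3,4-bis(benzyloxy)-2-hydroxyphenyl]-3-[2,3,4-tris(benzyloxy)-5-bromophenyl]propan-1-ol | O[C@@H](c1ccc(OCc2ccccc2)cc1)C[C@@H](c1cc(Br)c(OCc2ccccc2)c(OCc2ccccc2)c1OCc1ccccc1)c1ccc(OCc2ccccc2)c(OCc2ccccc2)c1O
F5 | step 11 | disodium (2E)-3-[3,4-bis(benzyloxy)-2-oxidophenyl]-3-[2,3,4-tris(benzyloxy)-5-bromophenyl]prop-2-enoate | [Na+].[Na+].[O-]C(=O)/C=C(/c1cc(Br)c(OCc2ccccc2)c(OCc2ccccc2)c1OCc1ccccc1)c1ccc(OCc2ccccc2)c(OCc2ccccc2)c1[O-]
F6 | step 11 | (3R)-3-[3,4-bis(benzyloxy)-2-hydroxyphenyl]-3-[2,3,4-tris(benzyloxy)-5-bromophenyl]propanoic acid | OC(=O)C[C@@H](c1cc(Br)c(OCc2ccccc2)c(OCc2ccccc2)c1OCc1ccccc1)c1ccc(OCc2ccccc2)c(OCc2ccccc2)c1O
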